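Everything rests on cutting the C6–C7 bond of the cyclohexane ring (C5–C10). Ring carbon C6 is flanked by the branched centres C5 and C7. Its acyloxy group stands axial on the face of the axial C10 methyl, an arrangement that hydride attack on a ketone delivers. C6 is planned as a carbonyl and, one step earlier, as an acyl radical. Released from a phenyl selenoester, it closes the carbocycle 6-exo onto C7 of an E-enoate and fixes C7. The precursor is an open chain with C5, C8, C9 and C10 in place and a cis C8/C9 acetonide. C5 carries a saturated 1,3-dioxan-5-yl group as latent acrolein, since an isopropenyl group would invite allyl-assisted loss of CO.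

Key step: step 12

Numbering: C5–C10 form the carbocycle. C1/C2 are the vinyl group, later the oxirane. C4 with C3 and C15 is the three-carbon unit on C5. C11–C13 are the lactone carbons. O6–O9 are the oxygens on C6–C9. Compounds 19 and 20 keep the full carbon skeleton, and only the C4 unit is carried at the saturated 1,3-diol level.
Assumption: the (1R,2R) antipode of the bishydroxamic acid ligand in step 19 is taken to deliver oxygen to the Si face of C1. This sense of induction has to be verified on 32, and the other antipode is used if it proves mismatched.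
Remark: 23 and 24 (at C11) and 30 and 31 (at C4) are epimer mixtures at centres that become trigonal again, so these centres carry no stereo label.

Step 1
Reactants: 1 2,3-O-isopropylidene-D-erythronolactone
Product: 2 2,3-O-isopropylidene-D-erythrose (lactol)
Conditions: i-Bu2AlH (1.1 equiv), CH2Cl2, −78 °C; aq potassium sodium tartrate
Reagents that add atoms: none
Why: Low-temperature i-Bu2AlH reduction of a γ-lactone stops at the lactol because the aluminium hemiacetal survives until work-up, and C8 and C9 are not touched.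

Step 2
Reactants: 2 2,3-O-isopropylidene-D-erythrose (lactol)
Product: 3 [(4R,5S)-5-ethynyl-2,2-dimethyl-1,3-dioxolan-4-yl]methanol
Conditions: dimethyl (1-diazo-2-oxopropyl)phosphonate, K2CO3, MeOH, rt → 40 °C
Reagents that add atoms: dimethyl (1-diazo-2-oxopropyl)phosphonate CC(=O)C(=[N+]=[N-])P(=O)(OC)OC
Why: The Ohira–Bestmann variant of the Seyferth–Gilbert homologation works on lactols through their open hydroxy aldehyde form, turns the former lactone carbon into C10 and adds C1 as a terminal alkyne, and consumes the small aldehyde fraction fast enough to keep C9 from epimerising.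

Step 3
Reactants: 3 [(4R,5S)-5-ethynyl-2,2-dimethyl-1,3-dioxolan-4-yl]methanol
Product: 4 O7 tert-butyldimethylsilyl ether of 3
Conditions: t-BuMe2SiCl, imidazole, CH2Cl2, rt
Reagents that add atoms: tert-butyldimethylsilyl chloride CC(C)(C)[Si](C)(C)Cl
Why: Imidazole-promoted silylation of the only hydroxyl group protects O7 against the organometallic steps that follow.

Step 4
Reactants: 4 O7 tert-butyldimethylsilyl ether of 3
Product: 6 methyl 3-[(4S,5R)-5-(silyloxymethyl)-2,2-dimethyl-1,3-dioxolan-4-yl]prop-2-ynoate, via lithium acetylide 5 (not isolated)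
Conditions: n-BuLi, THF, −78 °C; ClCO2Me, −78 °C → 0 °C
Reagents that add atoms: methyl chloroformate COC(=O)Cl
Why: Lithiation of a terminal alkyne and C-acylation with a chloroformate is the standard entry to 2-ynoates and adds C2.

Step 5
Reactants: 6 methyl 3-[(4S,5R)-5-(silyloxymethyl)-2,2-dimethyl-1,3-dioxolan-4-yl]prop-2-ynoate
Product: 7 methyl (Z)-3-[(4S,5R)-5-(silyloxymethyl)-2,2-dimethyl-1,3-dioxolan-4-yl]but-2-enoate
Conditions: Me2CuLi (from CuI and MeLi), THF, −78 °C; MeOH then aq NH4Cl at −78 °C
Reagents that add atoms: lithium dimethylcuprate [Li+].C[Cu-]C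
Why: Conjugate addition of Me2CuLi to a 2-ynoate is a syn carbocupration, so protonation of the alkenylcopper species at −78 °C leaves the new methyl group cis to H1 and C9 cis to C2, which is the Z geometry that step 9 requires.

Step 6
Reactants: 7 methyl (Z)-3-[(4S,5R)-5-(silyloxymethyl)-2,2-dimethyl-1,3-dioxolan-4-yl]but-2-enoate
Product: 8 (Z)-3-[(4S,5R)-5-(silyloxymethyl)-2,2-dimethyl-1,3-dioxolan-4-yl]but-2-en-1-ol
Conditions: i-Bu2AlH (2.5 equiv), CH2Cl2, −78 °C; aq potassium sodium tartrate
Reagents that add atoms: none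
Why: i-Bu2AlH reduces the enoate 1,2 to the allylic alcohol without changing the alkene geometry, the silyl ether or the acetonide.

Step 7
Reactants: 9 2-(2,2-dimethyl-1,3-dioxan-5-yl)ethanol
Product: 10 2-(2,2-dimethyl-1,3-dioxan-5-yl)acetic acid
Conditions: TEMPO (cat.), NaClO2, NaOCl (cat.), MeCN/aq NaH2PO4–Na2HPO4 (pH 6.7), 35 °C
Reagents that add atoms: sodium chlorite [Na+].[O-]Cl=O
Why: The TEMPO-catalysed NaClO2 oxidation takes a primary alcohol to the acid at nearly neutral pH, which the acid-labile dioxane tolerates.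

Step 8
Reactants: 8 (Z)-3-[(4S,5R)-5-(silyloxymethyl)-2,2-dimethyl-1,3-dioxolan-4-yl]but-2-en-1-ol; 10 2-(2,2-dimethyl-1,3-dioxan-5-yl)acetic acid
Product: 11 (Z)-allylic ester of 8 and 10
Conditions: DCC, DMAP (cat.), CH2Cl2, 0 °C → rt
Reagents that add atoms: none
Why: Steglich esterification joins the two fragments under neutral conditions that leave the Z-alkene and both acetonides intact.

Step 9
Reactants: 11 (Z)-allylic ester of 8 and 10
Product: 15 (5S,8R,9S,10S)-hydroxy acid with C5 dioxanyl group plus C10 methyl/vinyl quaternary centre, via lithium enolate 12 (not isolated), via silyl ketene acetal 13 (not isolated), via silyl ester 14 (not isolated)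
Conditions: LiN(i-Pr)2, THF/DMPU (4:1), −78 °C; t-BuMe2SiCl; −78 °C → 60 °C; then Bu4NF, THF, rt; citric acid work-up
Reagents that add atoms: none
Why: Ireland–Claisen rearrangement: LiN(i-Pr)2 in THF/DMPU gives the enolate with C4 cis to OLi and hence the (Z)-silyl ketene acetal, whose chair transition state with the (Z)-alkene fixes the C5/C10 relationship, while A(1,3) strain in the (Z)-alkene holds H9 in the alkene plane so that C8 with its CH2OSi arm covers one face and C5 bonds to C10 on the other, setting both centres relative to C9; fluoride then frees the acid and O7 in the same flask.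

Step 10
Reactants: 15 (5S,8R,9S,10S)-hydroxy acid; 16 tert-butyl (triphenylphosphoranylidene)acetate
Product: 18 E-enoate acid (C7=C11 tert-butyl enoate), via aldehyde 17 (not isolated)
Conditions: TEMPO (cat.), PhI(OAc)2 (1.1 equiv), CH2Cl2, rt; then 16 (3 equiv), rt
Reagents that add atoms: none
Why: One-pot oxoammonium oxidation and Wittig olefination avoids handling the epimerisable α-alkoxy aldehyde, and the stabilised ylide, used in excess to tolerate the free acid, gives the E-enoate.

Step 11
Reactants: 18 E-enoate acid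
Product: 19 Se-phenyl (5S,8R,9S,10S)-selenoester enoate (cyclisation precursor)
Conditions: N-(phenylseleno)phthalimide, Bu3P, CH2Cl2, 0 °C → rt
Reagents that add atoms: N-(phenylseleno)phthalimide O=C1c2ccccc2C(=O)N1[Se]c1ccccc1
Why: Activation of the acid as an acyloxyphosphonium salt and capture by phenylselenolate (Bu3P/N-phenylselenophthalimide method) forms the selenoester under neutral conditions, without free selenol that could add to the enoate and without epimerising C5.

Step 12
Reactants: 19 Se-phenyl (5S,8R,9S,10S)-selenoester enoate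
Product: 20 (5S,7R,8R,9S,10S)-cyclohexanone with C6 ketone and C7 CH2CO2t-Bu arm
Conditions: (Me3Si)3SiH (1.1 equiv), Et3B (0.3 equiv), air, benzene (0.01 M), rt
Reagents that add atoms: none
Why: The silyl radical takes the phenylseleno group from 19, the nucleophilic C6 acyl radical adds to the electron-poor C7 of the enoate, and the C11 radical next to the ester is quenched by (Me3Si)3SiH, which carries the chain. The closest known reaction type is the cyclisation of selenoester-derived acyl radicals onto α,β-unsaturated esters and β-alkoxyacrylates under silane/Et3B/air conditions. The cyclohexanone ring (C5–C10) closes in the 6-exo-trig mode. C7, the only new stereocentre, is set by a chair transition state with the C5 dioxanyl group and O8 equatorial, so the C11 arm also takes an equatorial place trans to O8, and since this centre is α to the ketone and equatorial it is also the thermodynamic one. The step needs ring closure to beat loss of CO and direct hydrogen transfer, which the substrate secures because C5 carries only saturated groups (decarbonylation would give a plain secondary radical), the acceptor is activated, the quaternary C10 and the cis-dioxolane fold the chain, the silane is a slow hydrogen donor at high dilution, and initiation at room temperature disfavours fragmentation. The C10 vinyl group is out of reach, since attack on it would be 4-exo or 5-endo.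

Step 13
Reactants: 20 (5S,7R,8R,9S,10S)-cyclohexanone
Product: 21 (6S)-axial C6 alcohol
Conditions: Li[HB(s-Bu)3], THF, −78 °C → −20 °C; aq NH4Cl
Reagents that add atoms: none
Why: The bulky borohydride attacks the C6 ketone from the equatorial side because the axial trajectory is closed by the axial C10 methyl group, which gives the axial alcohol on the methyl face, and the tert-butyl ester resists attack by the neighbouring alkoxide.

Step 14
Reactants: 21 (6S)-axial C6 alcohol
Product: 25 tert-butyl 2-substituted acrylate (C11=C13 installed), via dilithio derivative 22 (not isolated), via Mannich base 23 (not isolated), via methiodide 24 (not isolated)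
Conditions: LiN(i-Pr)2 (2.5 equiv), THF, −78 °C; (CH2=NMe2)I, −78 °C → rt, aq work-up; MeI, CH2Cl2/MeOH, rt; aq NaHCO3, CH2Cl2, rt
Reagents that add atoms: N,N-dimethylmethyleneiminium iodide C[N+](C)=C.[I-]
Why: Mannich reaction of the ester enolate with Eschenmoser's salt followed by quaternisation and E1cB loss of trimethylamine is the standard α-methylenation, placed here because the tert-butyl ester is the only enolisable group and no base-sensitive function is yet present.

Step 15
Reactants: 25 tert-butyl 2-substituted acrylate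
Product: 26 C6 isobutyrate
Conditions: (i-PrCO)2O, DMAP (1 equiv), Et3N, toluene, 60 °C
Reagents that add atoms: isobutyric anhydride CC(C)C(=O)OC(=O)C(C)C
Why: DMAP-catalysed acylation with the anhydride at elevated temperature esterifies the only free hydroxyl group, hindered as it is by the syn-axial methyl group.

Step 16
Reactants: 26 C6 isobutyrate
Product: 28 α-methylene trans-γ-lactone triol (O9H plus C3/C15 diol), via seco acid 27 (not isolated)
Conditions: CF3CO2H/H2O (9:1), 0 °C → rt
Reagents that add atoms: none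
Why: Aqueous CF3CO2H cleaves both acetonides and the tert-butyl ester, and the acid then closes the trans-fused γ-lactone on the equatorial O8, since O6 is acylated and the axial O9 cannot reach C12, while the monosubstituted vinyl group and the acrylate are not protonated under these conditions.

Step 17
Reactants: 28 α-methylene trans-γ-lactone triol
Product: 30 C3/C15 monoacetate, via cyclic orthoacetate 29 (not isolated)
Conditions: MeC(OMe)3, PPTS (cat.), CH2Cl2, rt; then 90% aq AcOH, rt
Reagents that add atoms: trimethyl orthoacetate CC(OC)(OC)OC; water O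
Why: Cyclic orthoester formation needs a diol, so only the C3/C15 1,3-diol is engaged, and mild hydrolysis of the cyclic orthoacetate opens it to exactly one acetate and one free hydroxyl (orthoester route to diol monoesters).

Step 18
Reactants: 30 C3/C15 monoacetate
Product: 32 2-substituted acrolein (C4=C3 and C15 aldehyde), via acetoxy aldehyde 31 (not isolated)
Conditions: TEMPO (cat.), PhI(OAc)2, CH2Cl2, rt; then Et3N, 0 °C
Reagents that add atoms: none
Why: The oxoammonium oxidation takes the primary alcohol in preference to the hindered axial C9 carbinol, and the β-acetoxy aldehyde loses acetic acid by E1cB elimination on addition of Et3N, giving the acrolein with no regiochemical alternative.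

Step 19
Reactants: 32 2-substituted acrolein
Product: 33 target CNP0496100.1
Conditions: VO(Oi-Pr)3 (5 mol %), (1R,2R)-N,N'-dihydroxy-N,N'-bis(diphenylacetyl)cyclohexane-1,2-diamine (10 mol %), cumene hydroperoxide, toluene, 0 °C → rt
Reagents that add atoms: cumene hydroperoxide CC(C)(OO)c1ccccc1
Why: In the vanadium-catalysed asymmetric epoxidation of homoallylic alcohols the metal binds O9 and reaches only the homoallylic C1=C2 bond, the two electron-poor alkenes stay inert, and because the two substrate-controlled vanadate transition states are close in energy the C1 configuration (R, oxygen on the Si face) is left to the chiral bishydroxamate ligand.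

Compound list
1 | 2,3-O-isopropylidene-D-erythronolactone, (3aR,6aR) | O=C1[C@@H]2OC(C)(C)O[C@@H]2CO1 | starting material
2 | 2,3-O-isopropylidene-D-erythrose, lactol, anomer mixture | OC1[C@@H]2OC(C)(C)O[C@@H]2CO1 | intermediate
3 | [(4R,5S)-5-ethynyl-2,2-dimethyl-1,3-dioxolan-4-yl]methanol (C8 R, C9 S) | C#C[C@@H]1OC(C)(C)O[C@@H]1CO | intermediate
4 | O7 tert-butyldimethylsilyl ether of 3 | C#C[C@@H]1OC(C)(C)O[C@@H]1CO[Si](C)(C)C(C)(C)C | intermediate
5 | lithium acetylide of 4 | [Li]C#C[C@@H]1OC(C)(C)O[C@@H]1CO[Si](C)(C)C(C)(C)C | intermediate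
6 | methyl 3-[(4S,5R)-5-(tert-butyldimethylsilyloxymethyl)-2,2-dimethyl-1,3-dioxolan-4-yl]prop-2-ynoate | COC(=O)C#C[C@@H]1OC(C)(C)O[C@@H]1CO[Si](C)(C)C(C)(C)C | intermediate
7 | methyl (Z)-3-[(4S,5R)-5-(tert-butyldimethylsilyloxymethyl)-2,2-dimethyl-1,3-dioxolan-4-yl]but-2-enoate, C9 cis to C2 | COC(=O)/C=C(/C)[C@@H]1OC(C)(C)O[C@@H]1CO[Si](C)(C)C(C)(C)C | intermediate
8 | (Z)-allylic alcohol from 7 | OC/C=C(/C)[C@@H]1OC(C)(C)O[C@@H]1CO[Si](C)(C)C(C)(C)C | intermediate
9 | 2-(2,2-dimethyl-1,3-dioxan-5-yl)ethanol | OCCC1COC(C)(C)OC1 | starting material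
10 | 2-(2,2-dimethyl-1,3-dioxan-5-yl)acetic acid | OC(=O)CC1COC(C)(C)OC1 | intermediate
11 | (Z)-allylic ester of 8 and 10 | O=C(CC1COC(C)(C)OC1)OC/C=C(/C)[C@@H]1OC(C)(C)O[C@@H]1CO[Si](C)(C)C(C)(C)C | intermediate
12 | lithium enolate of 11, C4 cis to OLi | [Li]O/C(=C\C1COC(C)(C)OC1)OC/C=C(/C)[C@@H]1OC(C)(C)O[C@@H]1CO[Si](C)(C)C(C)(C)C | intermediate
13 | (Z)-tert-butyldimethylsilyl ketene acetal of 11, C4 cis to OSi | CC(C)(C)[Si](C)(C)O/C(=C\C1COC(C)(C)OC1)OC/C=C(/C)[C@@H]1OC(C)(C)O[C@@H]1CO[Si](C)(C)C(C)(C)C | intermediate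
14 | silyl ester of the rearranged acid (5S,8R,9S,10S), O7 still silylated | CC(C)(C)[Si](C)(C)OC(=O)[C@@H](C1COC(C)(C)OC1)[C@](C)(C=C)[C@@H]1OC(C)(C)O[C@@H]1CO[Si](C)(C)C(C)(C)C | intermediate
15 | (5S,8R,9S,10S)-hydroxy acid: C6 acid, C5 dioxanyl, C10 methyl and vinyl, C8/C9 cis-acetonide, C7 CH2OH | OC(=O)[C@@H](C1COC(C)(C)OC1)[C@](C)(C=C)[C@@H]1OC(C)(C)O[C@@H]1CO | intermediate
16 | tert-butyl (triphenylphosphoranylidene)acetate | CC(C)(C)OC(=O)C=P(c1ccccc1)(c1ccccc1)c1ccccc1 | starting material
17 | C7 aldehyde of 15 | OC(=O)[C@@H](C1COC(C)(C)OC1)[C@](C)(C=C)[C@@H]1OC(C)(C)O[C@@H]1C=O | intermediate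
18 | (5S,8R,9S,10S)-acid with E-configured C7=C11 tert-butyl enoate | OC(=O)[C@@H](C1COC(C)(C)OC1)[C@](C)(C=C)[C@@H]1OC(C)(C)O[C@@H]1/C=C/C(=O)OC(C)(C)C | intermediate
19 | Se-phenyl selenoester of 18 (key-step precursor) | O=C([Se]c1ccccc1)[C@@H](C1COC(C)(C)OC1)[C@](C)(C=C)[C@@H]1OC(C)(C)O[C@@H]1/C=C/C(=O)OC(C)(C)C | intermediate
20 | (5S,7R,8R,9S,10S)-cyclohexanone: C6 ketone, equatorial C7 CH2CO2t-Bu, C8/C9 cis-acetonide, axial C10 methyl, equatorial vinyl, equatorial C5 dioxanyl (key-step product) | CC1(C)O[C@@H]2[C@@H](CC(=O)OC(C)(C)C)C(=O)[C@@H](C3COC(C)(C)OC3)[C@](C)(C=C)[C@@H]2O1 | intermediate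
21 | (5S,6S,7S,8R,9S,10S)-axial C6 alcohol | CC1(C)O[C@@H]2[C@@H](CC(=O)OC(C)(C)C)[C@@H](O)[C@@H](C3COC(C)(C)OC3)[C@](C)(C=C)[C@@H]2O1 | intermediate
22 | dilithio derivative of 21 (O6 alkoxide and ester enolate) | CC1(C)O[C@@H]2[C@@H](C=C(O[Li])OC(C)(C)C)[C@@H](O[Li])[C@@H](C3COC(C)(C)OC3)[C@](C)(C=C)[C@@H]2O1 | intermediate
23 | C11 dimethylaminomethyl Mannich base, C11 epimers | CC1(C)O[C@@H]2[C@@H](C(CN(C)C)C(=O)OC(C)(C)C)[C@@H](O)[C@@H](C3COC(C)(C)OC3)[C@](C)(C=C)[C@@H]2O1 | intermediate
24 | methiodide of 23 | CC1(C)O[C@@H]2[C@@H](C(C[N+](C)(C)C)C(=O)OC(C)(C)C)[C@@H](O)[C@@H](C3COC(C)(C)OC3)[C@](C)(C=C)[C@@H]2O1.[I-] | intermediate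
25 | tert-butyl acrylate with C11=C13, free axial O6H | CC1(C)O[C@@H]2[C@@H](C(=C)C(=O)OC(C)(C)C)[C@@H](O)[C@@H](C3COC(C)(C)OC3)[C@](C)(C=C)[C@@H]2O1 | intermediate
26 | C6 isobutyrate of 25 | CC1(C)O[C@@H]2[C@@H](C(=C)C(=O)OC(C)(C)C)[C@@H](OC(=O)C(C)C)[C@@H](C3COC(C)(C)OC3)[C@](C)(C=C)[C@@H]2O1 | intermediate
27 | seco acid: tetraol acrylic acid | O[C@@H]1[C@@H](C(=C)C(=O)O)[C@@H](OC(=O)C(C)C)[C@@H](C(CO)CO)[C@](C)(C=C)[C@@H]1O | intermediate
28 | (5S,6S,7S,8R,9S,10S)-α-methylene-12,8-lactone with O9H and C3/C15 diol | C=C1C(=O)O[C@@H]2[C@@H]1[C@@H](OC(=O)C(C)C)[C@@H](C(CO)CO)[C@](C)(C=C)[C@@H]2O | intermediate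
29 | cyclic methyl orthoacetate of the C3/C15 diol | C=C1C(=O)O[C@@H]2[C@@H]1[C@@H](OC(=O)C(C)C)[C@@H](C3COC(C)(OC)OC3)[C@](C)(C=C)[C@@H]2O | intermediate
30 | monoacetate of the C3/C15 diol, C4 epimers | C=C1C(=O)O[C@@H]2[C@@H]1[C@@H](OC(=O)C(C)C)[C@@H](C(CO)COC(C)=O)[C@](C)(C=C)[C@@H]2O | intermediate
31 | β-acetoxy aldehyde, C4 epimers | C=C1C(=O)O[C@@H]2[C@@H]1[C@@H](OC(=O)C(C)C)[C@@H](C(C=O)COC(C)=O)[C@](C)(C=C)[C@@H]2O | intermediate
32 | (5R,6S,7S,8R,9S,10S)-enal with C10 vinyl group | C=C1C(=O)O[C@@H]2[C@@H]1[C@@H](OC(=O)C(C)C)[C@@H](C(=C)C=O)[C@](C)(C=C)[C@@H]2O | intermediate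
33 | CNP0496100.1, (1R,5R,6S,7S,8R,9S,10S) | C=C1C(=O)O[C@@H]2[C@@H]1[C@@H](OC(=O)C(C)C)[C@@H](C(=C)C=O)[C@](C)([C@@H]1CO1)[C@@H]2O | target

Total step count: 19. Longest linear sequence: 18 (steps 1–6 and 8–19). Step 7 is a one-step side branch.

Steps most likely to fail

Step 12. The acyl radical may lose CO or pick up hydrogen before it reaches C7, or it may close through the flipped chair with erosion at C7. The fallback sets out from 18 and joins C6 and C7 through a ketyl radical, which cannot fragment.
- Acid 18 is converted with 1-chloro-N,N,2-trimethylpropenylamine into the acid chloride F1.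
- F1 is reduced with Bu3SnH and Pd(PPh3)4 to the C6 aldehyde F2.
- SmI2 in THF/t-BuOH then effects a 6-exo ketyl–olefin cyclisation onto the enoate to give the C6 carbinol F3.
- Dess–Martin oxidation of F3 comes back to the route at 20, where C7 can settle in its equatorial position.

Step 9. Facial discrimination at C10 by the C9 centre may be too low, or competition between chair and boat may erode C5. The fallback sets out from 11 and puts both elements under reagent control. The ester is enolised with a chiral 2-bromo-4,5-diphenyl-1,3-bis(arylsulfonyl)-1,3,2-diazaborolidine and a tertiary amine in CH2Cl2. The boron ketene acetal rearranges between −78 °C and −20 °C to the O7-silylated acid F4. Bu4NF then removes the silyl ether and the route is rejoined at 15.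

Step 19. Oxygen transfer to the monosubstituted vinyl group may be sluggish, and the catalyst may fail to override the substrate bias at C1. The fallback sets out from 32 and gives up facial control in the epoxidation. VO(acac)2 with t-BuOOH gives 33 together with the C1 epimer F5. A hydrolytic kinetic resolution follows, using (salen)Co(OAc) and half an equivalent of water (salen = N,N'-bis(3,5-di-tert-butylsalicylidene)cyclohexane-1,2-diamine dianion, in the antipode matched to the (1S)-oxirane). It opens only F5 to the 1,2-diol F6. F6 is removed by chromatography, which leaves 33.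

Further compounds
F1 | step 12 | acid chloride of 18 | O=C(Cl)[C@@H](C1COC(C)(C)OC1)[C@](C)(C=C)[C@@H]1OC(C)(C)O[C@@H]1/C=C/C(=O)OC(C)(C)C
F2 | step 12 | C6 aldehyde | O=C[C@@H](C1COC(C)(C)OC1)[C@](C)(C=C)[C@@H]1OC(C)(C)O[C@@H]1/C=C/C(=O)OC(C)(C)C
F3 | step 12 | C6 carbinol, C6 epimers | CC1(C)O[C@@H]2[C@@H](CC(=O)OC(C)(C)C)C(O)[C@@H](C3COC(C)(C)OC3)[C@](C)(C=C)[C@@H]2O1
F4 | step 9 | O7-silylated acid | OC(=O)[C@@H](C1COC(C)(C)OC1)[C@](C)(C=C)[C@@H]1OC(C)(C)O[C@@H]1CO[Si](C)(C)C(C)(C)C
F5 | step 19 | C1 epimer of 33 | C=C1C(=O)O[C@@H]2[C@@H]1[C@@H](OC(=O)C(C)C)[C@@H](C(=C)C=O)[C@](C)([C@H]1CO1)[C@@H]2O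
F6 | step 19 | 1,2-diol from F5 | C=C1C(=O)O[C@@H]2[C@@H]1[C@@H](OC(=O)C(C)C)[C@@H](C(=C)C=O)[C@](C)([C@H](O)CO)[C@@H]2O
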